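**Retrosynthetic overview**
1. Target ⇐ hydrogenolysis of its 3'-O-benzyl ether (benzyl masks the one free phenol through the base and oxidation steps).
2. Ring C (the pyranone, the only ring that is built) ⇐ I2/DMSO oxidative cyclisation of a 2'-hydroxychalcone; rings A and B come from commercial arenes.
3. Key C–C bond (future C2–C3) ⇐ intermolecular Claisen–Schmidt aldol condensation of 2'-hydroxy-3',4',5',6'-tetramethoxyacetophenone with 3-benzyloxy-4,5-dimethoxybenzaldehyde.
4. Ring A ketone ⇐ 2,3,4-trimethoxybenzaldehyde by Dakin oxidation, O-methylation, Vilsmeier formylation, second Dakin oxidation, ortho C-acetylation.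
5. Ring B aldehyde ⇐ 5-bromovanillin by Cu-mediated hydroxylation, selective 4-O-methylation, 3-O-benzylation.

Assumption: the target has no stereocentre (it is achiral), so no enantiocontrol is needed; the only stereo-element on the route is the E double bond of the chalcone.

**Route**

Step 1
Reactants: 1 2,3,4-trimethoxybenzaldehyde
Product: 3 2,3,4-trimethoxyphenol, via 2,3,4-trimethoxyphenyl formate 2 (not isolated)
Conditions: mCPBA, CH2Cl2, 0 °C → rt; then MeOH, Et3N (cat.), rt, N2
Reagents that add atoms: mCPBA (3-chloroperoxybenzoic acid), OOC(=O)c1cccc(Cl)c1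
Why: Baeyer–Villiger (Dakin-type) oxidation in which the electron-rich aryl group (ortho and para OMe) migrates in the Criegee adduct, and the labile aryl formate is then cleaved by base-catalysed methanolysis.

Step 2
Reactants: 3 2,3,4-trimethoxyphenol
Product: 4 1,2,3,4-tetramethoxybenzene
Conditions: MeI, K2CO3, acetone, reflux, N2
Reagents that add atoms: iodomethane, CI
Why: Williamson ether synthesis (SN2 O-methylation of the phenoxide), clean because the phenol is the only acidic site.

Step 3
Reactants: 4 1,2,3,4-tetramethoxybenzene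
Product: 6 2,3,4,5-tetramethoxybenzaldehyde, via aryl iminium dichlorophosphate 5 (not isolated)
Conditions: POCl3, DMF, 0 °C → 80 °C; then H2O, 60 °C
Reagents that add atoms: N,N-dimethylformamide, CN(C)C=O; water, O
Why: Vilsmeier–Haack formylation (electrophilic aromatic substitution) at one of the two symmetry-equivalent free positions, each activated by an ortho and a para methoxy group, and the aldehyde formed is deactivated against a second formylation.

Step 4
Reactants: 6 2,3,4,5-tetramethoxybenzaldehyde
Product: 8 2,3,4,5-tetramethoxyphenol, via 2,3,4,5-tetramethoxyphenyl formate 7 (not isolated)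
Conditions: mCPBA, CH2Cl2, 0 °C → rt; then MeOH, Et3N (cat.), rt, N2
Reagents that add atoms: mCPBA (3-chloroperoxybenzoic acid), OOC(=O)c1cccc(Cl)c1
Why: Baeyer–Villiger (Dakin-type) oxidation with aryl migration favoured by the ortho methoxy donor, followed by methanolysis of the formate to the air-sensitive phenol, which is used directly.

Step 5
Reactants: 8 2,3,4,5-tetramethoxyphenol
Product: 10 1-(2-hydroxy-3,4,5,6-tetramethoxyphenyl)ethan-1-one, via difluoroboron chelate 9 (not isolated)
Conditions: AcOH, BF3·OEt2 (3 equiv), 85 °C, 3 h; then H2O, 60 °C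
Reagents that add atoms: acetic acid, CC(=O)O
Why: BF3-mediated Friedel–Crafts (Fries-type) ortho C-acylation at the single unsubstituted ring position, driven by formation of the difluoroboron chelate of the ortho-hydroxy ketone, which is hydrolysed in the aqueous stage.

Step 6
Reactants: 11 5-bromovanillin (3-bromo-4-hydroxy-5-methoxybenzaldehyde)
Product: 12 5-hydroxyvanillin (3,4-dihydroxy-5-methoxybenzaldehyde)
Conditions: 8% aq. NaOH, Cu powder (cat.), reflux, N2, 24 h
Reagents that add atoms: sodium hydroxide, [Na+].[OH-]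
Why: Copper-catalysed Ullmann-type hydroxylation (substitution of aryl bromide by hydroxide), in which the aldehyde survives because the para-phenoxide deactivates it toward Cannizzaro disproportionation.

Step 7
Reactants: 12 5-hydroxyvanillin
Product: 13 3-hydroxy-4,5-dimethoxybenzaldehyde
Conditions: Me2SO4 (1.05 equiv), Na2CO3 (1.1 equiv), acetone, reflux, N2
Reagents that add atoms: dimethyl sulfate, COS(=O)(=O)OC
Why: Regioselective Williamson O-methylation, because the 4-OH para to the formyl group is much more acidic than the 3-OH, so one equivalent of weak base forms only the 4-phenoxide.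

Step 8
Reactants: 13 3-hydroxy-4,5-dimethoxybenzaldehyde
Product: 14 3-(benzyloxy)-4,5-dimethoxybenzaldehyde
Conditions: BnBr, K2CO3, DMF, 60 °C
Reagents that add atoms: benzyl bromide, BrCc1ccccc1
Why: Williamson O-benzylation of the remaining phenol, giving a protecting group that is stable to the KOH and I2/DMSO steps and removable by neutral hydrogenolysis.

Step 9
Reactants: 10 1-(2-hydroxy-3,4,5,6-tetramethoxyphenyl)ethan-1-one; 14 3-(benzyloxy)-4,5-dimethoxybenzaldehyde
Product: 16 (E)-3-[3-(benzyloxy)-4,5-dimethoxyphenyl]-1-(2-hydroxy-3,4,5,6-tetramethoxyphenyl)prop-2-en-1-one, via racemic aldol adduct 15 (not isolated)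
Conditions: KOH (50% aq., excess), EtOH, rt, 48 h
Reagents that add atoms: none
Why: Claisen–Schmidt crossed aldol condensation in which only the methyl ketone can enolise and only the aldehyde is electrophilic, and the racemic aldol 15 loses water by E1cB to the conjugated, thermodynamically favoured E-enone (its stereocentre is erased).

Step 10
Reactants: 16 the (E)-2'-hydroxychalcone
Product: 18 3'-(benzyloxy)-5,6,7,8,4',5'-hexamethoxyflavone, via racemic flavanone 17 (not isolated)
Conditions: I2 (10 mol%), DMSO, 130 °C, 3 h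
Reagents that add atoms: none
Why: Iodine-catalysed oxidative cyclisation, in which intramolecular oxa-Michael addition of the 2'-phenol gives flavanone 17, α-iodination and loss of HI aromatise the pyranone (erasing the transient C2 stereocentre), and DMSO re-oxidises HI to I2.

Step 11
Reactants: 18 3'-(benzyloxy)-5,6,7,8,4',5'-hexamethoxyflavone
Product: 19 3'-hydroxy-5,6,7,8,4',5'-hexamethoxyflavone
Conditions: H2 (1 atm), 10% Pd/C, EtOAc/MeOH, rt
Reagents that add atoms: none
Why: Catalytic hydrogenolysis of the benzyl aryl ether over palladium metal, mild enough to leave the vinylogous-ester C2=C3 bond, the carbonyl and the six methyl ethers untouched.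

**Compound list**
1 | 2,3,4-trimethoxybenzaldehyde | COc1ccc(C=O)c(OC)c1OC | starting material
2 | 2,3,4-trimethoxyphenyl formate | COc1ccc(OC=O)c(OC)c1OC | intermediate
3 | 2,3,4-trimethoxyphenol | COc1ccc(O)c(OC)c1OC | intermediate
4 | 1,2,3,4-tetramethoxybenzene | COc1ccc(OC)c(OC)c1OC | intermediate
5 | N,N-dimethyl-(2,3,4,5-tetramethoxybenzylidene)iminium dichlorophosphate | COc1cc(C=[N+](C)C)c(OC)c(OC)c1OC.[O-]P(Cl)(Cl)=O | intermediate
6 | 2,3,4,5-tetramethoxybenzaldehyde | COc1cc(C=O)c(OC)c(OC)c1OC | intermediate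
7 | 2,3,4,5-tetramethoxyphenyl formate | COc1cc(OC=O)c(OC)c(OC)c1OC | intermediate
8 | 2,3,4,5-tetramethoxyphenol | COc1cc(O)c(OC)c(OC)c1OC | intermediate
9 | difluoroboron chelate of 10 (O,O-BF2 complex of the phenoxide and ketone oxygens) | CC1=[O+][B-](F)(F)Oc2c(OC)c(OC)c(OC)c(OC)c12 | intermediate
10 | 1-(2-hydroxy-3,4,5,6-tetramethoxyphenyl)ethan-1-one (2'-hydroxy-3',4',5',6'-tetramethoxyacetophenone) | CC(=O)c1c(O)c(OC)c(OC)c(OC)c1OC | intermediate
11 | 5-bromovanillin (3-bromo-4-hydroxy-5-methoxybenzaldehyde) | COc1cc(C=O)cc(Br)c1O | starting material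
12 | 5-hydroxyvanillin (3,4-dihydroxy-5-methoxybenzaldehyde) | COc1cc(C=O)cc(O)c1O | intermediate
13 | 3-hydroxy-4,5-dimethoxybenzaldehyde | COc1cc(C=O)cc(O)c1OC | intermediate
14 | 3-(benzyloxy)-4,5-dimethoxybenzaldehyde | COc1cc(C=O)cc(OCc2ccccc2)c1OC | intermediate
15 | racemic 3-[3-(benzyloxy)-4,5-dimethoxyphenyl]-3-hydroxy-1-(2-hydroxy-3,4,5,6-tetramethoxyphenyl)propan-1-one | COc1cc(C(O)CC(=O)c2c(O)c(OC)c(OC)c(OC)c2OC)cc(OCc2ccccc2)c1OC | intermediate
16 | (E)-3-[3-(benzyloxy)-4,5-dimethoxyphenyl]-1-(2-hydroxy-3,4,5,6-tetramethoxyphenyl)prop-2-en-1-one | COc1cc(/C=C/C(=O)c2c(O)c(OC)c(OC)c(OC)c2OC)cc(OCc2ccccc2)c1OC | intermediate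
17 | racemic 2-[3-(benzyloxy)-4,5-dimethoxyphenyl]-5,6,7,8-tetramethoxychroman-4-one | COc1cc(C2CC(=O)c3c(OC)c(OC)c(OC)c(OC)c3O2)cc(OCc2ccccc2)c1OC | intermediate
18 | 3'-(benzyloxy)-5,6,7,8,4',5'-hexamethoxyflavone | COc1cc(-c2cc(=O)c3c(OC)c(OC)c(OC)c(OC)c3o2)cc(OCc2ccccc2)c1OC | intermediate
19 | 3'-hydroxy-5,6,7,8,4',5'-hexamethoxyflavone (achiral) | COc1cc(-c2cc(=O)c3c(OC)c(OC)c(OC)c(OC)c3o2)cc(O)c1OC | target

**Summary**
Total step count: 11 (five to ketone 10, three to aldehyde 14, three after convergence).
Longest linear sequence: 8 steps (1 → 3 → 4 → 6 → 8 → 10 → 16 → 18 → 19; steps 1–5, 9, 10, 11).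

**Three steps most likely to fail, each with a fallback**

Step 5 (BF3-mediated C-acetylation of the very electron-rich, air-sensitive phenol 8; risks are partial O-demethylation, O-acetate formation without migration, and oxidation to quinones). The fallback sets out from 8 and replaces electrophilic acylation by directed ortho-metalation. The phenol is protected with MOMCl and i-Pr2NEt in CH2Cl2 at 0 °C to give 1-(methoxymethoxy)-2,3,4,5-tetramethoxybenzene F1. Its only ring hydrogen, flanked by the OMOM and OMe groups, is removed with n-BuLi in THF at 0 °C to give [2-(methoxymethoxy)-3,4,5,6-tetramethoxyphenyl]lithium F2, which is not isolated. Acylation with N-methoxy-N-methylacetamide (Weinreb amide) gives 1-[2-(methoxymethoxy)-3,4,5,6-tetramethoxyphenyl]ethan-1-one F3. Removal of the MOM group with HCl in MeOH at rt comes back to the route at 10.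

Step 7 (selective 4-O-methylation of catechol 12; risks are the 3-O-methyl isomer, dimethylation to 3,4,5-trimethoxybenzaldehyde, and catechol oxidation). The fallback sets out from 11, fixes the regiochemistry through the bromine position, and also bypasses step 6. The single phenol is methylated with MeI and K2CO3 in DMF to give 3-bromo-4,5-dimethoxybenzaldehyde F4. Miyaura borylation (B2pin2, Pd(dppf)Cl2, KOAc, dioxane, 90 °C) gives 3,4-dimethoxy-5-(4,4,5,5-tetramethyl-1,3,2-dioxaborolan-2-yl)benzaldehyde F5. Oxidation of the C–B bond with NaBO3·4H2O in THF/H2O at rt comes back to the route at 13.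

Step 10 (I2/DMSO oxidative cyclisation; risks are HI-mediated loss of the 5-OMe or the benzyl group, ring iodination, and stalling at flavanone 17). The fallback sets out from 14, with ketone 10 used unchanged as the partner, and builds ring C at the flavone oxidation level through an intermolecular Claisen condensation. Pinnick oxidation (NaClO2, NaH2PO4, 2-methyl-2-butene, t-BuOH/H2O) gives 3-(benzyloxy)-4,5-dimethoxybenzoic acid F6. Oxalyl chloride with catalytic DMF in CH2Cl2 gives 3-(benzyloxy)-4,5-dimethoxybenzoyl chloride F7. The lithium dianion of 10 (LiN(SiMe3)2, 3.5 equiv, THF, −78 °C → rt) is C-acylated by F7 to give 1-[3-(benzyloxy)-4,5-dimethoxyphenyl]-3-(2-hydroxy-3,4,5,6-tetramethoxyphenyl)propane-1,3-dione F8. Cyclodehydration with catalytic p-TsOH in refluxing toluene comes back to the route at 18, so steps 9 and 10 are both replaced.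

**Further compounds**
F1 | step 5 | 1-(methoxymethoxy)-2,3,4,5-tetramethoxybenzene | COCOc1cc(OC)c(OC)c(OC)c1OC
F2 | step 5 | [2-(methoxymethoxy)-3,4,5,6-tetramethoxyphenyl]lithium | [Li]c1c(OCOC)c(OC)c(OC)c(OC)c1OC
F3 | step 5 | 1-[2-(methoxymethoxy)-3,4,5,6-tetramethoxyphenyl]ethan-1-one | CC(=O)c1c(OCOC)c(OC)c(OC)c(OC)c1OC
F4 | step 7 | 3-bromo-4,5-dimethoxybenzaldehyde | COc1cc(C=O)cc(Br)c1OC
F5 | step 7 | 3,4-dimethoxy-5-(4,4,5,5-tetramethyl-1,3,2-dioxaborolan-2-yl)benzaldehyde | COc1cc(C=O)cc(B2OC(C)(C)C(C)(C)O2)c1OC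
F6 | step 10 | 3-(benzyloxy)-4,5-dimethoxybenzoic acid | COc1cc(C(=O)O)cc(OCc2ccccc2)c1OC
F7 | step 10 | 3-(benzyloxy)-4,5-dimethoxybenzoyl chloride | COc1cc(C(Cl)=O)cc(OCc2ccccc2)c1OC
F8 | step 10 | 1-[3-(benzyloxy)-4,5-dimethoxyphenyl]-3-(2-hydroxy-3,4,5,6-tetramethoxyphenyl)propane-1,3-dione | COc1cc(C(=O)CC(=O)c2c(O)c(OC)c(OC)c(OC)c2OC)cc(OCc2ccccc2)c1OC
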